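If I replace each curve by its mean rate, one ratio of two readings gives an order in free catalyst, and I can test the bend of the curves afterwards.

| flask | substrate | coupling partner | free catalyst | remark |
|---|---|---|---|---|
| amber | 0.80 M | 3 equiv | 0.28 mol% | run made earlier |
| green | 0.80 M | 3 equiv | 0.44 mol% | run made earlier |
| flask | 0.80 M | 3.00 equiv | 0.2 mol% |  |

- amber (time / h: product / %, substrate / %): 0.500: 2.3, 96.8; 0.833: 4.0, 95.5; 1.33: 8.3, 92.5; 2.50: 13.7, 85.8; 4.00: 21.2, 77.7; 6.00: 31.9, 67.7
- green (time / h: product / %, substrate / %): 0.417: 3.7, 97.2; 1.33: 10.0, 89.9; 2.50: 18.8, 80.1; 4.00: 29.4, 70.0; 5.00: 36.2, 63.3; 6.00: 43.2, 57.1

(scatter of a reading: 0.5 percentage points)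

- apparent order in free catalyst when 30% of the substrate are converted (percent change of the rate of making product for one percent more free catalyst charged)
- apparent order in coupling partner when 30% of the substrate are converted (percent change of the rate of making product for one percent more coupling partner charged)

- the numbers in the tables scatter by 0.5 percentage points (one standard deviation)
- no earlier run changes the charge of coupling partner; that part of a forecast is a guess

After 6.00 h the amber run holds 31.9% product and the green run 43.2%. The logarithm of that ratio over the logarithm of the ratio of loadings is 0.671; this is my mean-rate order, with a scatter of 0.0431. The later stretch of both runs alone, from 2.50 h on, gives 0.649, which differs by less than that scatter, so within the scatter of these two runs the mean costs little.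

My first bounds on the order in free catalyst are 1, for units working singly, and 0.5, for units held mostly in pairs. Assuming the order does not fall as the loading falls, the floor for this flask tightens to two scatters below the reading, 0.585. For coupling partner in this flask I take a floor of 0, supposing that it does not slow the reaction. If one partner goes per product and the whole slackening of the green run is blamed on partner, a rough reading of the ceiling is 0.981.

The forecast gives 0.72 for free catalyst, above my floor, and 0.3 for coupling partner, below my ceiling, saying of the latter that “this is largely a guess”.

The flask gives 0.80 in free catalyst, higher than the mean-rate order, and 0.049 in coupling partner.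

    catalyst intermediate A ⇌ by-product + catalyst intermediate B (K = 0.930 M, k = 4000 h⁻¹)
    catalyst intermediate C → free catalyst + product (k = 84.0 h⁻¹)
    substrate + catalyst intermediate B ⇌ catalyst intermediate C (K = 4.60 M⁻¹, k = 120 M⁻¹ h⁻¹)
    coupling partner + free catalyst → catalyst intermediate A (k = 160 M⁻¹ h⁻¹)
    2 catalyst intermediate C ⇌ resting dimer, settled at all times (K = 1500 M⁻¹)

In this flask the resting dimer, a form outside the working round (an off-cycle species), holds 34.1% of the catalyst charged at 0.800 h and 23.4% at 8.00 h. Carried down from the amber run by the ratio of loadings to the power 0.671, the mean rate of making product, with product read as conversion, puts 30% conversion at 7.07 h, and this flask reaches it after 7.14 h.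

Readings and results come from a simulation for an exercise.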